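Does more nucleophile carry the electrophile further in a fixed time, or does the electrophile's loss ignore it?

* part of the electrophile that has reacted at the end, oak
* part of the electrophile that has reacted at the end, larch
* what raising the equivalents of nucleophile from its lowest to its highest value here does to the part of the electrophile that has reacted (changes below 5 percentage points count as none) (it rises / it falls / no change)

| flask | electrophile | nucleophile | gas | remark | time |
|---|---|---|---|---|---|
| spring | 0.25 M | 0.74 equiv | 11 mM (held) | run made earlier |  |
| summer | 0.25 M | 1.5 equiv | 11 mM (held) | run made earlier |  |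
| winter | 0.25 M | 2.1 equiv | 11 mM (held) | run made earlier |  |
| oak | 0.25 M | 1.00 equiv | 11 mM (held) |  | 30 h |
| larch | 0.25 M | 2.00 equiv | 11 mM (held) |  | 30 h |

- spring (time / h: electrophile / %, target / %): 1.50: 94.6, 3.3; 4.00: 89.4, 10.4; 10.0: 80.4, 18.2; 20.0: 68.4, 24.4
- summer (time / h: electrophile / %, target / %): 2.50: 86.5, 13.0; 8.00: 66.5, 29.9; 15.0: 54.1, 39.0; 20.0: 44.9, 43.5
- winter (time / h: electrophile / %, target / %): 1.50: 89.1, 11.4; 4.00: 73.3, 25.7; 10.0: 51.6, 43.0; 20.0: 31.6, 56.6

(standard deviation of a reading: 1 percentage point)

- at the start none of the gas is in solution

Turn the question round. For "no change", the runs would have to lie closer together than 5 percentage points. Yet at 20.0 h the spring run has lost 31.6% of its electrophile and the winter run 68.4%. That gap of 37 points is 7.36 margins wide, though it spans more nucleophile than separates oak from larch, so the opposite outcome looks remote but still needs a reckoning for these two flasks.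

How much the nucleophile matters needs one number. Suppose electrophile and nucleophile are consumed one for one, and divide the rate of loss by [electrophile][nucleophile]. If that ratio holds steady, then with E the fraction of electrophile left and q the equivalents, ln[(E+q−1)/(qE)] = (q−1)κt. I call κ the charge-scaled constant, an apparent second-order constant in units of the electrophile charge.

Your last readings give 0.0345 h⁻¹ for winter, and much the same for spring, 0.0341 h⁻¹. Carrying the winter value to 30 h, I reckon 50.8% reacted for oak and 78.4% for larch.

The forecast, finding that this form “gives nearly the same constant in all three runs”, says 50% and 77%, a little below mine, and it rises.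

The flasks give 47.6% for oak and 76.3% for larch, so it rises, by 29 points.

    electrophile + nucleophile ⇌ acid set free + target (K = 0.470, k = 0.159 M⁻¹ h⁻¹)
    nucleophile + acid set free ⇌ protonated nucleophile, settled at all times (K = 2400 M⁻¹)
    acid set free + free base ⇌ salt of the base (K = 248 M⁻¹, k = 2.43 M⁻¹ h⁻¹)
    gas ⇌ free base, rate k4*(csat - [free base]) (kL = 3.07 h⁻¹)
    electrophile + target → side product (k = 0.0603 M⁻¹ h⁻¹)

My 78.4% for larch stands close to the 76.3% computed. In larch at 6.55 h, the electrophile's half-life by the forward nucleophile step is 13 h, shorter than the 140 h by the path over target to side product. In larch at 30.0 h the forward step still uses electrophile 2.8 times as fast as the side path, a narrower margin than before.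

For the neighbouring flask, larch read at 8.0 h, 0.0345 h⁻¹ gives 38.8% reacted. The computed neighbouring flask gives 40.5%.

The numbers in the tables are calculated with constants of no real substance, noise included.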